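The chemist who ran dusk and winter changed one charge between them, the protic impurity, and late in both runs two flat amounts stand.

| setting | dusk | winter | flask |
|---|---|---|---|
| starting material | 0.50 M | 0.50 M | 0.50 M |
| other conformer | 1 equiv | 1 equiv | 1.00 equiv |
| protic impurity | 0.075 M | 0.30 M | 0.150 M |
| remark | run made earlier | run made earlier |  |
| time |  |  | 12 d |

| run | time / d | isomer of the product A / % | target / % |
|---|---|---|---|
| dusk | 1.67 | 53.6 | 2.2 |
| dusk | 4.00 | 52.8 | 0.9 |
| dusk | 8.00 | 53.6 | 0.9 |
| dusk | 12.0 | 53.3 | 1.4 |
| winter | 1.04 | 31.8 | 4.3 |
| winter | 2.00 | 31.7 | 1.5 |
| winter | 5.00 | 31.6 | 1.3 |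
| winter | 12.0 | 31.3 | 1.1 |

(standard deviation of a reading: 0.3 percentage points)

- ratio of isomer of the product A to target at 12 min
- ratio of isomer of the product A to target at 12 d
- which of isomer of the product A and target there is more of at 12 d



Isomer of the product A averages 53.3% in dusk and 31.6% in winter. We take that drop in molarity and divide it by the added impurity, which gives 0.966, the impurity toll, isomer lost per impurity charged. Counted from dusk, the toll puts the flask's plateau at 46.1%.

Target's late readings in the two runs average 1.12%, and we take this floor over to the flask. Our ratio at 12 d is plateau over floor, 41.1. Each reading carries a scatter of 0.3 percentage points, and the plateau is far larger than the floor, so the floor carries the ratio's uncertainty.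

The forecast gives 40 at 12 d, with isomer of the product A ahead, and 1.5 at 12 min, which is earlier than the first reading: “This is an extrapolation and very uncertain, since no early data exist.” We reckon nothing there.

The flask gives 1.25 at 12 min and 48.2 at 12 d, with 46.3% isomer of the product A against 0.960% target.

    starting material ⇌ other conformer (K = 8.50, k = 0.140 h⁻¹)
    starting material → target (k = 0.330 h⁻¹)
    other conformer → isomer of the product A (k = 0.480 h⁻¹)
    starting material + target → side product (k = 0.840 M⁻¹ h⁻¹)
    other conformer + protic impurity → quenched substrate (k = 29.0 M⁻¹ h⁻¹)
    target ⇌ isomer of the product B (K = 22.0, k = 0.0720 h⁻¹)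

The relaxation half-life of target and isomer of the product B, 0.384 d by that step alone, is short against the 12 d. Target in the flask stands at 0.960% after 6.00 d and at 0.960% after 120 d. The toll's plateau was 46.1%, and protic impurity, limiting reagent of its quench, stands in the flask at 0% of its charge after 12.0 d. For the neighbour with 0.060 M of protic impurity the toll gives 54.8%, and that flask holds 55.1% of isomer of the product A.

The data stem from a simulated flask from invented constants.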